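**Plan**

1. Cuts (locants in the note below): the side chain at C1'=C2' (Horner–Wadsworth–Emmons) and at C1–CH2OH (formaldehyde aldol); ring D at C2–C14 and C10–C13 (double Mannich across a C1 ketone); rings A and B together at C4–C5 and C5–C6 (intramolecular Buchner reaction).
2. Forward order: ring C is the five-membered ring of 4-methoxy-1-indanone; one step closes ring B and expands the benzene ring to ring A; ring D, the quaternary C1 and the side chain follow.
3. Enabling feature: ring A is the six benzene carbons of a 4-methoxyindane (C1, C2, C3, C4, C6, C10) plus the diazo carbon C5, which inserts between ring-fusion carbon C6 and its free ortho carbon C4; the methoxy carbon becomes the C1 ketone.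
4. Stereochemistry: C7 and C8 from an iridium-catalysed asymmetric cis-hydrogenation; C10 and C2 from the substrate-controlled double Mannich reaction; C1 from a face-selective aldol; C3' from a CBS reduction.

Key step: step 7

Locants used below: C1 = quaternary carbon bearing CH2OH and the side chain; C2 = CH bearing C14H2N; C3, C4 = ring CH2; C5=C6 = ring alkene (C6 bonded to C7 and C10); C7 = ring-fusion CH; C8 = CH(CO2Me); C9 = CH2; C10 = quaternary carbon bearing C13H2N; C11 (on C7) and C12 (on C5) = CH2 groups of ring B; C1'–C5' = side chain from C1. Ring A = C1-C2-C3-C4-C5-C6-C10; ring B = C5-C6-C7-C11-C12; ring C = C6-C7-C8-C9-C10; ring D = C1-C2-C14-N-C13-C10.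

In step 4 the phosphinooxazoline ligand is defined as the enantiomer that gives the (1S,2S) cis diester.

**Route**

Step 1
Reactants: 1 4-methoxy-1-indanone; 2 dimethyl carbonate
Product: 3 methyl 4-methoxy-1-oxoindane-2-carboxylate
Conditions: NaH, THF, 65 °C; then aq. HCl
Reagents that add atoms: dimethyl carbonate, COC(=O)OC
Why: Claisen-type C-methoxycarbonylation of the indanone enolate should be driven by formation of the stabilised β-ketoester enolate; no stereocentre of consequence is formed.

Step 2
Reactants: 3 methyl 4-methoxy-1-oxoindane-2-carboxylate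
Product: 4 methyl 7-methoxy-3-(trifluoromethylsulfonyloxy)-1H-indene-2-carboxylate
Conditions: NaH, Et2O, 0 °C; then (CF3SO2)2O, 0 to 25 °C
Reagents that add atoms: trifluoromethanesulfonic anhydride, FC(F)(F)S(=O)(=O)OS(=O)(=O)C(F)(F)F
Why: O-triflation of the β-ketoester enolate (enol triflate formation) should fix the C7=C8 double bond and activate C7 for cross-coupling.

Step 3
Reactants: 4 methyl 7-methoxy-3-(trifluoromethylsulfonyloxy)-1H-indene-2-carboxylate; 5 (2-tert-butoxy-2-oxoethyl)zinc chloride
Product: 6 methyl 3-(2-tert-butoxy-2-oxoethyl)-7-methoxy-1H-indene-2-carboxylate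
Conditions: Pd(PPh3)4 (5 mol%), THF, 60 °C
Reagents that add atoms: (2-tert-butoxy-2-oxoethyl)zinc chloride, CC(C)(C)OC(=O)C[Zn]Cl
Why: Negishi cross-coupling of the Reformatsky reagent with the electron-poor vinyl triflate should install the C11–C12 acetate arm on C7, oxidative addition into the C–O bond of a β-triflyloxy acrylate being easy.

Step 4
Reactants: 6 methyl 3-(2-tert-butoxy-2-oxoethyl)-7-methoxy-1H-indene-2-carboxylate
Product: 7 methyl (1S,2S)-1-(2-tert-butoxy-2-oxoethyl)-4-methoxyindane-2-carboxylate (cis)
Conditions: H2 (50 bar), [Ir(cod)(L)][B(C6H3(CF3)2)4] (2 mol%, L = 2-[2-(diphenylphosphino)phenyl]-4-isopropyl-4,5-dihydrooxazole, the enantiomer that delivers 7), CH2Cl2, 25 °C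
Reagents that add atoms: none
Why: iridium phosphinooxazoline-catalysed asymmetric hydrogenation of a tetrasubstituted indene should add H2 syn to one face, which sets C7 and C8 together as the cis pair, the absolute sense being fixed by the ligand.

Step 5
Reactants: 7 methyl (1S,2S)-1-(2-tert-butoxy-2-oxoethyl)-4-methoxyindane-2-carboxylate
Product: 8 2-[(1S,2S)-4-methoxy-2-(methoxycarbonyl)indan-1-yl]acetic acid
Conditions: CF3CO2H, CH2Cl2, 0 to 25 °C
Reagents that add atoms: none
Why: acidolysis of the tert-butyl ester (E1 loss of 2-methylpropene) should free the acetic acid arm while the methyl ester at C8 survives.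

Step 6
Reactants: 8 2-[(1S,2S)-4-methoxy-2-(methoxycarbonyl)indan-1-yl]acetic acid; 9 (trimethylsilyl)diazomethane
Product: 11 methyl (1S,2S)-1-(3-diazo-2-oxopropyl)-4-methoxyindane-2-carboxylate, via acid chloride 10 (not isolated)
Conditions: (COCl)2, DMF (cat.), CH2Cl2, 0 to 25 °C; evaporate; Me3SiCHN2 (2 M in hexanes), MeCN/THF, 0 °C
Reagents that add atoms: (trimethylsilyl)diazomethane, C[Si](C)(C)C=[N+]=[N-]
Why: acid chloride formation and C-acylation of the silyl diazomethane with loss of chlorotrimethylsilane (diazoketone synthesis of the Arndt–Eistert type) should give the α-diazoketone without a base able to epimerise C8.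

Step 7
Reactants: 11 methyl (1S,2S)-1-(3-diazo-2-oxopropyl)-4-methoxyindane-2-carboxylate
Product: 13 ring A/B/C 1-methoxycycloheptatriene with C12 ketone and C8 ester (double bonds C1=C2 C3=C4 C6=C10), via norcaradiene 12 (not isolated)
Conditions: Rh2(OAc)4 (1 mol%), CH2Cl2, 40 °C, slow addition of 11
Reagents that add atoms: none
Why: Loss of N2 gives a rhodium carbene at C5 that adds across the arene bond between ring-fusion carbon C6 and its free ortho carbon C4 to give norcaradiene 12, whose 6π disrotatory electrocyclic opening cleaves the C4–C6 σ bond and leaves C5 inserted between them, so that the benzene ring becomes the seven-membered ring A (intramolecular Buchner reaction). The closest known reaction type is the rhodium-catalysed cyclisation of 1-diazo-4-arylbutan-2-ones to dihydroazulenones, which includes indan-1-yl tethers and methoxy arenes. Ring B closes in the cyclopropanation as a five-membered ring through the C5–C6 bond (the tether C7–C11–C12 delivers the carbene to the ipso carbon, a 5-exo-type closure), and ring A arises from the three-membered ring by ring opening, not by a closure of its own. The only new stereocentre, C5–H, is fixed by the tether (the carbene reaches only the arene face that carries the C7 arm) and disappears when C5 becomes sp2 in step 9. The step needs addition at C6–C4 instead of the other ortho bond C6–C10 or C–H insertion: C10 is the fully substituted ring-fusion carbon (addition there would give a strained propellane), C4 is para to the methoxy group and the most electron-rich position, the C8–H bond is deactivated by its ester and lies trans to the tether, and dirhodium tetraacetate favours arene addition over insertion.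

Step 8
Reactants: 13 ring A/B/C 1-methoxycycloheptatriene with C12 ketone and C8 ester
Product: 14 3,4-dihydro derivative of 13 (double bonds C1=C2 and C6=C10)
Conditions: KO2CN=NCO2K, AcOH, MeOH, 0 to 25 °C
Reagents that add atoms: none
Why: diimide reduction transfers H2 in a concerted syn fashion only to the unhindered 1,2-disubstituted C3=C4 bond, so the trisubstituted enol ether and the tetrasubstituted C6=C10 bond should survive; a conjugated double-bond isomer of 13 would converge on the same material in step 9.

Step 9
Reactants: 14 3,4-dihydro derivative of 13; 15 methylamine hydrochloride; 16 formaldehyde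
Product: 18 ring A–D amino diketone (bridging C1 ketone and C12 enone; N-methyl piperidine joined at C10 and C2), via ene-dione 17 (not isolated)
Conditions: 37% aq. CH2O (2.2 equiv), MeNH2·HCl (1.1 equiv), AcOH, MeOH, 65 °C; then aq. NaOH
Reagents that add atoms: methylamine hydrochloride, CN.Cl; formaldehyde, C=O; water, O
Why: aqueous acid hydrolyses the dienol ether to the C1 ketone (17, a vinylogous 1,3-diketone whose acidic hydrogen sits at C10/C5, so C7 is not touched) and a double Mannich annulation then joins C10 and C2 across the C1 carbonyl; the reversible Mannich steps should funnel to the strain-free bicyclo[4.3.1] product and not to the bridged cyclopentanone from C5/C11, and the iminium carbon should enter at C10 on the convex face away from the C8 ester and the C11–C12 bridge, giving C13 cis to H7 and, through the bridge, the C2 configuration.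

Step 10
Reactants: 18 ring A–D amino diketone
Product: 19 C1/C12 diol
Conditions: NaBH4, CeCl3·7H2O, MeOH, -40 to 0 °C
Reagents that add atoms: none
Why: Luche reduction should give clean 1,2-reduction of the C12 enone to the allylic alcohol; the bridging C1 ketone is reduced as well and restored in step 12, the two carbinol configurations being irrelevant.

Step 11
Reactants: 19 C1/C12 diol
Product: 20 C1 alcohol with C12 as CH2
Conditions: Et3SiH, CF3CO2H, CH2Cl2, -20 to 0 °C; then aq. NaHCO3, MeOH
Reagents that add atoms: none
Why: ionic deoxygenation, in which acid ionises only the allylic C12 alcohol to the C12–C5–C6 allyl cation and hydride from triethylsilane adds to the less hindered terminus C12, should keep the tetrasubstituted C5=C6 bond; the non-allylic C1 alcohol is inert and the low temperature disfavours protonation of the alkene.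

Step 12
Reactants: 20 C1 alcohol
Product: 21 C1 ketone (3-methyl-3-azabicyclo[4.3.1] core with rings B and C)
Conditions: Dess–Martin periodinane, pyridine, CH2Cl2, 25 °C
Reagents that add atoms: none
Why: Dess–Martin oxidation of the secondary C1 alcohol should return the bridging ketone; its α-carbons cannot epimerise (C10 quaternary, C2 a bridgehead).

Step 13
Reactants: 21 C1 ketone; 22 (methoxymethyl)triphenylphosphonium chloride
Product: 24 C1 carbaldehyde (C1 epimers), via enol ether 23 (not isolated)
Conditions: KN(SiMe3)2, THF, 0 to 50 °C; then 2 M aq. HCl, THF, 25 °C; NaHCO3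
Reagents that add atoms: (methoxymethyl)triphenylphosphonium chloride, COC[P+](c1ccccc1)(c1ccccc1)c1ccccc1.[Cl-]; water, O
Why: Wittig methoxymethylenation of the bridging ketone and hydrolysis of the enol ether (one-carbon homologation) should give the aldehyde; the C1 epimer mixture is of no consequence because C1 is planarised in step 14.

Step 14
Reactants: 24 C1 carbaldehyde; 16 formaldehyde
Product: 25 C1 hydroxymethyl carbaldehyde (CH2OH syn to the C3–C6 bridge)
Conditions: 37% aq. CH2O, Et3N (0.3 equiv), THF, 45 °C
Reagents that add atoms: formaldehyde, C=O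
Why: amine-catalysed crossed aldol reaction of the α-branched aldehyde with formaldehyde creates the quaternary C1; formaldehyde should approach the enol over ring A (one syn-axial hydrogen at C3 and the flat sp2 C6) and not over the piperidine (two syn-axial hydrogens at C13 and C14), which puts CH2OH syn to the C3–C6 bridge and the formyl group (future side chain) syn to nitrogen.

Step 15
Reactants: 25 C1 hydroxymethyl carbaldehyde; 26 diethyl (2-oxobutyl)phosphonate
Product: 27 side-chain E-enone
Conditions: Ba(OH)2·8H2O, THF/H2O (40:1), 25 °C
Reagents that add atoms: diethyl (2-oxobutyl)phosphonate, CCC(=O)CP(=O)(OCC)OCC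
Why: Horner–Wadsworth–Emmons olefination of the neopentyl aldehyde with the β-ketophosphonate under mild barium hydroxide conditions should give the E-enone and tolerate the free hydroxyl group and the methyl ester.

Step 16
Reactants: 27 side-chain E-enone
Product: 28 (S)-allylic alcohol
Conditions: (R)-2-methyl-CBS-oxazaborolidine (0.2 equiv), catecholborane (4 equiv), toluene/CH2Cl2, -78 °C; then aq. NaOH
Reagents that add atoms: none
Why: Corey–Bakshi–Shibata reduction, with the alkenyl group as the large and ethyl as the small substituent, should give the (S)-carbinol at C3' under catalyst control with the (R)-oxazaborolidine, the excess borane being taken up by the free hydroxyl group and the amine.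

Step 17
Reactants: 28 (S)-allylic alcohol
Product: 29 target CNP0291564.1
Conditions: KO2CN=NCO2K (excess), AcOH, MeOH, 25 °C
Reagents that add atoms: none
Why: diimide reduction of the 1,2-disubstituted side-chain alkene should leave the tetrasubstituted C5=C6 bond and the allylic C–O bond untouched (no hydrogenolysis or isomerisation to the ketone as with palladium), which completes the target.

**Compound list**

1 | 4-methoxy-1-indanone | COc1cccc2C(=O)CCc12 | starting material
2 | dimethyl carbonate | COC(=O)OC | starting material
3 | methyl 4-methoxy-1-oxoindane-2-carboxylate (racemic, enolisable) | COC(=O)C1Cc2c(OC)cccc2C1=O | intermediate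
4 | methyl 7-methoxy-3-(trifluoromethylsulfonyloxy)-1H-indene-2-carboxylate | COC(=O)C1=C(OS(=O)(=O)C(F)(F)F)c2cccc(OC)c2C1 | intermediate
5 | (2-tert-butoxy-2-oxoethyl)zinc chloride | CC(C)(C)OC(=O)C[Zn]Cl | starting material
6 | methyl 3-(2-tert-butoxy-2-oxoethyl)-7-methoxy-1H-indene-2-carboxylate | COC(=O)C1=C(CC(=O)OC(C)(C)C)c2cccc(OC)c2C1 | intermediate
7 | methyl (1S,2S)-1-(2-tert-butoxy-2-oxoethyl)-4-methoxyindane-2-carboxylate (cis) | COC(=O)[C@H]1Cc2c(OC)cccc2[C@H]1CC(=O)OC(C)(C)C | intermediate
8 | 2-[(1S,2S)-4-methoxy-2-(methoxycarbonyl)indan-1-yl]acetic acid | COC(=O)[C@H]1Cc2c(OC)cccc2[C@H]1CC(=O)O | intermediate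
9 | (trimethylsilyl)diazomethane | C[Si](C)(C)C=[N+]=[N-] | starting material
10 | acid chloride of 8 (not isolated) | COC(=O)[C@H]1Cc2c(OC)cccc2[C@H]1CC(=O)Cl | intermediate
11 | methyl (1S,2S)-1-(3-diazo-2-oxopropyl)-4-methoxyindane-2-carboxylate | COC(=O)[C@H]1Cc2c(OC)cccc2[C@H]1CC(=O)C=[N+]=[N-] | intermediate
12 | norcaradiene with cyclopropane C4–C5–C6 (not isolated) | COC1=C2C[C@H](C(=O)OC)[C@@H]3CC(=O)[C@H]4[C@H](C=C1)[C@@]234 | intermediate
13 | ring A/B/C cycloheptatriene: 1-OMe, C1=C2, C3=C4, C6=C10, C12 ketone, C8 ester, H5 anti to H7 | COC1=CC=C[C@@H]2C(=O)C[C@H]3[C@@H](C(=O)OC)CC1=C23 | intermediate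
14 | 3,4-dihydro derivative of 13 (C1=C2 enol ether, C6=C10) | COC1=CCC[C@@H]2C(=O)C[C@H]3[C@@H](C(=O)OC)CC1=C23 | intermediate
15 | methylamine hydrochloride | CN.Cl | starting material
16 | formaldehyde (37% aqueous) | C=O | starting material
17 | ene-dione: C1 ketone, C12 ketone, C5=C6, C10–H not defined (tautomer mixture, not isolated) | O=C1CCCC2=C3[C@@H](CC2=O)[C@@H](C(=O)OC)CC31 | intermediate
18 | ring A–D amino diketone: bridging C1 ketone, C12 enone, N-methyl piperidine at C10 and C2 | O=C1[C@H]2CCC3=C4[C@@H](CC3=O)[C@@H](C(=O)OC)C[C@]41CN(C)C2 | intermediate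
19 | C1/C12 diol (carbinol configurations not assigned) | OC1[C@H]2CCC3=C4[C@@H](CC3O)[C@@H](C(=O)OC)C[C@]41CN(C)C2 | intermediate
20 | C1 alcohol, C12 = CH2 (C1 configuration not assigned) | OC1[C@H]2CCC3=C4[C@@H](CC3)[C@@H](C(=O)OC)C[C@]41CN(C)C2 | intermediate
21 | C1 ketone | O=C1[C@H]2CCC3=C4[C@@H](CC3)[C@@H](C(=O)OC)C[C@]41CN(C)C2 | intermediate
22 | (methoxymethyl)triphenylphosphonium chloride | COC[P+](c1ccccc1)(c1ccccc1)c1ccccc1.[Cl-] | starting material
23 | C1 methoxymethylene enol ether (E/Z mixture, not isolated) | COC=C1[C@H]2CCC3=C4[C@@H](CC3)[C@@H](C(=O)OC)C[C@]41CN(C)C2 | intermediate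
24 | C1 carbaldehyde (C1 epimers) | O=CC1[C@H]2CCC3=C4[C@@H](CC3)[C@@H](C(=O)OC)C[C@]41CN(C)C2 | intermediate
25 | C1 hydroxymethyl carbaldehyde, CH2OH syn to the C3–C6 bridge | O=C[C@]1(CO)[C@H]2CCC3=C4[C@@H](CC3)[C@@H](C(=O)OC)C[C@]41CN(C)C2 | intermediate
26 | diethyl (2-oxobutyl)phosphonate | CCC(=O)CP(=O)(OCC)OCC | starting material
27 | side-chain E-enone (C1'=C2', C3' ketone) | CCC(=O)/C=C/[C@]1(CO)[C@H]2CCC3=C4[C@@H](CC3)[C@@H](C(=O)OC)C[C@]41CN(C)C2 | intermediate
28 | (S)-allylic alcohol at C3' | CC[C@H](O)/C=C/[C@]1(CO)[C@H]2CCC3=C4[C@@H](CC3)[C@@H](C(=O)OC)C[C@]41CN(C)C2 | intermediate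
29 | target CNP0291564.1 | CC[C@H](O)CC[C@]1(CO)[C@H]2CCC3=C4[C@@H](CC3)[C@@H](C(=O)OC)C[C@]41CN(C)C2 | target

**Step count**

Total steps: 17. Longest linear sequence: 17 steps (from 1); all other inputs are commercial reagents.

**Steps most likely to fail**

Step 9 (hydrolysis and double Mannich annulation). Aminomethylation may take place at C5 and C11 across the C12 ketone, may stop after one C–C bond, or the electrophile may approach C10 from the ester face. The fallback builds ring D stepwise with the first carbon placed at C2 by construction. It sets out from 14. The enol ether carbon C2 is amidoalkylated with tert-butyl (methoxymethyl)(methyl)carbamate and Me3SiOTf in CH2Cl2 at -78 °C (Mukaiyama–Mannich type); aqueous work-up gives the Boc-protected C2 Mannich base of the ene-dione F4. CF3CO2H removes the carbamate to give the C2 methylaminomethyl ene-dione trifluoroacetate F5. Aqueous formaldehyde in AcOH then closes ring D by an intramolecular Mannich reaction, which can reach only C10 through a six-membered transition state, and the route is rejoined at 18.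

Step 4 (asymmetric hydrogenation). Turnover on the tetrasubstituted alkene may be slow, enantioface discrimination may be poor, or the double bond may migrate before reduction. The fallback gives up catalyst control for resolution and sets out from 6. Hydrogenation over Pd/C in EtOAc adds H2 syn and gives the racemic cis diester, that is 7 together with the enantiomer of 7 F1. CF3CO2H gives the racemic acid, 8 together with the enantiomer of 8 F2. Crystallisation with 1-phenylethylamine (the amine enantiomer is chosen by trial) gives the less soluble 1-phenylethylammonium salt of 8 F3, and acidification returns 8, where the route is rejoined.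

Step 14 (aldol creating the quaternary C1). Formaldehyde may enter from the piperidine face, or selectivity may be low, and retro-aldol loss of formaldehyde may erode the product. The fallback inverts the order in which the two carbon substituents arrive and sets out from 21. Wittig reaction with (allyloxymethyl)triphenylphosphonium chloride and KN(SiMe3)2 gives the C1 allyloxymethylene enol ether F6. Heating in toluene at 150 °C brings about a Claisen rearrangement that delivers the allyl group (the future chain) to C1 on the face an external electrophile prefers and leaves the formyl group on the other face, giving the C1 allyl carbaldehyde F7. NaBH4 in MeOH gives the C1 allyl hydroxymethyl compound F8. RuHCl(CO)(PPh3)3 in toluene at 80 °C moves the double bond to give the C1 (E)-propenyl hydroxymethyl compound F9. Cross-metathesis with ethyl vinyl ketone (second-generation Hoveyda–Grubbs catalyst, amine protonated with TsOH, CH2Cl2, 40 °C) gives 27, where the route is rejoined.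

**Further compounds**

F1 | step 4 | enantiomer of 7 (formed with 7 as the racemate) | COC(=O)[C@@H]1Cc2c(OC)cccc2[C@@H]1CC(=O)OC(C)(C)C
F2 | step 4 | enantiomer of 8 (formed with 8 as the racemate) | COC(=O)[C@@H]1Cc2c(OC)cccc2[C@@H]1CC(=O)O
F3 | step 4 | 1-phenylethylammonium salt of 8 (one amine enantiomer, its stereocentre left unspecified in the SMILES) | COC(=O)[C@H]1Cc2c(OC)cccc2[C@H]1CC(=O)[O-].CC([NH3+])c1ccccc1
F4 | step 9 | Boc-protected C2 Mannich base of the ene-dione (C2 and C10 not defined) | O=C1C(CN(C)C(=O)OC(C)(C)C)CCC2=C3[C@@H](CC2=O)[C@@H](C(=O)OC)CC31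
F5 | step 9 | C2 methylaminomethyl ene-dione trifluoroacetate | O=C1C(CNC)CCC2=C3[C@@H](CC2=O)[C@@H](C(=O)OC)CC31.OC(=O)C(F)(F)F
F6 | step 14 | C1 allyloxymethylene enol ether | C=CCOC=C1[C@H]2CCC3=C4[C@@H](CC3)[C@@H](C(=O)OC)C[C@]41CN(C)C2
F7 | step 14 | C1 allyl carbaldehyde | C=CC[C@]1(C=O)[C@H]2CCC3=C4[C@@H](CC3)[C@@H](C(=O)OC)C[C@]41CN(C)C2
F8 | step 14 | C1 allyl hydroxymethyl compound | C=CC[C@]1(CO)[C@H]2CCC3=C4[C@@H](CC3)[C@@H](C(=O)OC)C[C@]41CN(C)C2
F9 | step 14 | C1 (E)-propenyl hydroxymethyl compound | C/C=C/[C@]1(CO)[C@H]2CCC3=C4[C@@H](CC3)[C@@H](C(=O)OC)C[C@]41CN(C)C2
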